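The formyl carbon is disconnected from ring carbon C1 and tied, as a CH2 group, to O-2' of the side chain on the neighbouring ring carbon C2. The feature exploited is the 1,5 relationship between the formyl carbon and O-2' across the benzene ring (CHO–C1–C2–C1'–C2'–O), which lets both sit in the pyran ring of an isochroman. One oxa-Pictet–Spengler operation on (R)-1-(2,3,5-trimethoxyphenyl)tridecan-2-ol, a homobenzylic alcohol carrying the stereocenter and a fully O-methylated ring, forms the C1–CH2 and O–CH2 bonds with tether-enforced regiochemistry. Acylative ring opening, oxidation and quinone-mediated demethylation then finish the target.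

Key step: step 6

Remark: ring carbons are numbered as in the benzaldehyde (C1 bears CHO, C2 the side chain, C3 and C6 the hydroxyls, C4 the methoxy group); side-chain carbons are C1' to C13'.
Remark: decylmagnesium bromide is taken as the commercial solution in diethyl ether.
Remark: the (S,S) catalyst of step 4 is chosen on the usual sense of the resolution for oxiranes with a plain alkyl or benzyl substituent; the configuration would be checked on 8 (Mosher esters), and the enantiomeric catalyst used if the sense proved opposite.

Step 1
Reactants: 1 o-eugenol (2-allyl-6-methoxyphenol)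
Product: 2 2-allyl-6-methoxy-1,4-benzoquinone
Conditions: (KSO3)2NO (2.2 equiv), KH2PO4 buffer, H2O/acetone, 0 °C → rt
Reagents that add atoms: potassium nitrosodisulfonate (Fremy's salt), [K+].[K+].[O-]S(=O)(=O)N([O])S(=O)(=O)[O-]
Why: Teuber oxidation, in which the phenoxyl radical is trapped at the free para carbon by a second nitrosodisulfonate radical and collapses to the para-quinone, the allyl group being inert to this one-electron oxidant.

Step 2
Reactants: 2 2-allyl-6-methoxy-1,4-benzoquinone
Product: 4 1-allyl-2,3,5-trimethoxybenzene, via 2-allyl-6-methoxyhydroquinone 3 (not isolated)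
Conditions: Na2S2O4, Bu4NBr (cat.), THF/H2O, rt; then KOH, Me2SO4, rt, under N2
Reagents that add atoms: dimethyl sulfate, COS(=O)(=O)OC
Why: Reductive O-methylation of a quinone, in which dithionite gives the hydroquinone and both phenoxides are alkylated under phase transfer (Williamson ether synthesis) before air can reoxidise them.

Step 3
Reactants: 4 1-allyl-2,3,5-trimethoxybenzene
Product: 5 racemic 2-(2,3,5-trimethoxybenzyl)oxirane
Conditions: mCPBA, NaHCO3, CH2Cl2, 0 °C → rt
Reagents that add atoms: 3-chloroperoxybenzoic acid (mCPBA), OOC(=O)c1cccc(Cl)c1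
Why: Prilezhaev epoxidation of the monosubstituted alkene under bicarbonate buffering, which keeps the epoxide from acid-induced opening; no stereocontrol is needed because the racemate is resolved in the next step.

Step 4
Reactants: 5 racemic 2-(2,3,5-trimethoxybenzyl)oxirane
Product: 6 (S)-2-(2,3,5-trimethoxybenzyl)oxirane
Conditions: (S,S)-(salen)Co(OAc) (0.5 mol%; trivalent cobalt; salen = dianion of N,N'-bis(3,5-di-tert-butylsalicylidene)-trans-cyclohexane-1,2-diamine), H2O (0.55 equiv), THF, 0 °C → rt
Reagents that add atoms: none
Why: Jacobsen hydrolytic kinetic resolution, in which the chiral cobalt salen complex should hydrolyse the (R)-epoxide much faster, so the unreacted (S)-epoxide carrying the future C2' stereocenter should be recovered in high enantiomeric purity and separated from the polar diol.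

Step 5
Reactants: 6 (S)-2-(2,3,5-trimethoxybenzyl)oxirane; 7 decylmagnesium bromide
Product: 8 (R)-1-(2,3,5-trimethoxyphenyl)tridecan-2-ol
Conditions: 7 (1.5 equiv), CuI (10 mol%), THF/Et2O, −30 → 0 °C; aq. NH4Cl
Reagents that add atoms: none
Why: Copper-catalysed SN2 opening of a terminal epoxide by a Grignard reagent at the unsubstituted carbon; the C–O bond at the stereocenter is not broken, so the configuration is kept and only the descriptor changes from S to R because the two carbon branches swap priority.

Step 6
Reactants: 8 (R)-1-(2,3,5-trimethoxyphenyl)tridecan-2-ol; 9 dimethoxymethane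
Product: 11 (3R)-5,6,8-trimethoxy-3-undecylisochroman, via methoxymethyl ether 10 (not isolated)
Conditions: CH2(OMe)2 (5 equiv), TMSOTf (trimethylsilyl trifluoromethanesulfonate, 2.2 equiv), CH2Cl2, 0 °C → rt; aq. NaHCO3
Reagents that add atoms: none
Why: Acetal exchange under the silyl triflate converts the alcohol into its methoxymethyl ether 10, loss of the second methoxy group gives an O-alkyl oxocarbenium ion, and the arene attacks its CH2 carbon through the free ring carbon ortho to the side chain, after which rearomatisation delivers the isochroman. The closest known reaction type is the oxa-Pictet–Spengler cyclisation of 2-arylethanols with formaldehyde acetals. The pyran ring closes in a 6-endo-trig mode. No stereocenter is created, and the carbinol carbon keeps its R configuration because its C–O bond is never cleaved. The step needs regioselective substitution at one ring carbon, and the tether secures it: the other ortho carbon carries a methoxy group and the carbon between the two methoxy groups is out of reach, while one para and one ortho methoxy group make the attacked carbon strongly nucleophilic.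

Step 7
Reactants: 11 (3R)-5,6,8-trimethoxy-3-undecylisochroman
Product: 12 (R)-1-[2-(bromomethyl)-3,5,6-trimethoxyphenyl]tridecan-2-yl acetate
Conditions: AcBr (1.5 equiv), ZnBr2 (10 mol%), CH2Cl2, 0 °C; crude product used directly
Reagents that add atoms: acetyl bromide, CC(=O)Br
Why: Lewis-acid-promoted acylative ether cleavage, in which O-acetylation of the ring oxygen gives an acyloxonium ion that opens only at the benzylic CH2–O bond (stabilised by the ortho and para methoxy groups), so bromide ends up on the benzylic carbon and the acetyl group on the side-chain oxygen with retention at the untouched stereocenter.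

Step 8
Reactants: 12 (R)-1-[2-(bromomethyl)-3,5,6-trimethoxyphenyl]tridecan-2-yl acetate
Product: 13 2-[(2R)-2-acetoxytridecyl]-3,4,6-trimethoxybenzaldehyde
Conditions: DMSO, NaHCO3, rt → 60 °C
Reagents that add atoms: dimethyl sulfoxide, CS(C)=O
Why: Kornblum oxidation, in which DMSO displaces the activated benzylic bromide and bicarbonate triggers collapse of the alkoxysulfonium salt to the aldehyde under conditions mild enough to spare the secondary acetate.

Step 9
Reactants: 13 2-[(2R)-2-acetoxytridecyl]-3,4,6-trimethoxybenzaldehyde
Product: 15 2-[(2R)-2-acetoxytridecyl]-3,6-dihydroxy-4-methoxybenzaldehyde, via formylquinone 14 (not isolated)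
Conditions: (NH4)2Ce(NO3)6 (2.5 equiv), MeCN/H2O, 0 °C; then EtOAc, aq. Na2S2O4, rt, under argon
Reagents that add atoms: water, O
Why: Oxidative demethylation of a para-dimethoxyarene by the one-electron cerium oxidant (water supplies both new oxygens, the para pair at C3 and C6 leaves as methanol, and the C4 methoxy group survives as a vinylogous ester), followed by dithionite reduction of quinone 14 to the hydroquinone, neither stage touching the acetate, the aldehyde or the stereocenter.

Compound list
1 | o-eugenol (2-allyl-6-methoxyphenol) | C=CCc1cccc(OC)c1O | starting material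
2 | 2-allyl-6-methoxy-1,4-benzoquinone | C=CCC1=CC(=O)C=C(OC)C1=O | intermediate
3 | 2-allyl-6-methoxybenzene-1,4-diol (2-allyl-6-methoxyhydroquinone, formed in the flask) | C=CCc1c(O)c(OC)cc(O)c1 | intermediate
4 | 1-allyl-2,3,5-trimethoxybenzene | C=CCc1c(OC)c(OC)cc(OC)c1 | intermediate
5 | racemic 2-(2,3,5-trimethoxybenzyl)oxirane | C1C(Cc2c(OC)c(OC)cc(OC)c2)O1 | intermediate
6 | (S)-2-(2,3,5-trimethoxybenzyl)oxirane | C1[C@H](Cc2c(OC)c(OC)cc(OC)c2)O1 | intermediate
7 | decylmagnesium bromide | CCCCCCCCCC[Mg]Br | starting material
8 | (R)-1-(2,3,5-trimethoxyphenyl)tridecan-2-ol | CCCCCCCCCCC[C@H](Cc1c(OC)c(OC)cc(OC)c1)O | intermediate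
9 | dimethoxymethane | COCOC | starting material
10 | (R)-1-[2-(methoxymethoxy)tridecyl]-2,3,5-trimethoxybenzene (methoxymethyl ether of 8, formed in the flask) | CCCCCCCCCCC[C@H](Cc1c(OC)c(OC)cc(OC)c1)OCOC | intermediate
11 | (3R)-5,6,8-trimethoxy-3-undecylisochroman | CCCCCCCCCCC[C@H](Cc1c(OC)c(OC)cc(OC)c1C2)O2 | intermediate
12 | (R)-1-[2-(bromomethyl)-3,5,6-trimethoxyphenyl]tridecan-2-yl acetate | CCCCCCCCCCC[C@H](Cc1c(OC)c(OC)cc(OC)c1CBr)OC(C)=O | intermediate
13 | 2-[(2R)-2-acetoxytridecyl]-3,4,6-trimethoxybenzaldehyde | CCCCCCCCCCC[C@H](Cc1c(OC)c(OC)cc(OC)c1C=O)OC(C)=O | intermediate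
14 | (R)-1-(2-formyl-5-methoxy-3,6-dioxocyclohexa-1,4-dien-1-yl)tridecan-2-yl acetate (formylquinone, formed in the flask) | CCCCCCCCCCC[C@H](CC1=C(C=O)C(=O)C=C(OC)C1=O)OC(C)=O | intermediate
15 | 2-[(2R)-2-acetoxytridecyl]-3,6-dihydroxy-4-methoxybenzaldehyde | CCCCCCCCCCC[C@H](Cc1c(O)c(OC)cc(O)c1C=O)OC(C)=O | target

Total step count: 9. Longest linear sequence: 9 steps (1 to 15).

Steps most likely to fail

Step 6 (key step). The oxocarbenium ion, or free methoxymethyl cation, may be captured by the arene of a second molecule (diarylmethane formation), or the reaction may stall at the acetal stage. Fallback: setting out from 8, the tether is abandoned and the carbon is introduced by direct electrophilic substitution. Acetylation (Ac2O, pyridine, DMAP, CH2Cl2) should give (R)-1-(2,3,5-trimethoxyphenyl)tridecan-2-yl acetate F1. Vilsmeier–Haack formylation (POCl3, DMF, 0 → 60 °C; aq. NaOAc) should then attack the ring carbon para to one methoxy group and ortho to another, in preference to the carbon wedged between two methoxy groups. The sequence comes back to the route at 13 and makes steps 7 and 8 unnecessary.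

Step 7. The very electron-rich benzylic bromide may ionise again and alkylate another arene or be solvolysed during work-up, and bromide with the zinc Lewis acid may cleave an aryl methyl ether. Fallback: setting out from 11, the benzylic C–O bond is opened with an oxygen nucleophile instead. Acetolysis (Ac2O, catalytic TMSOTf, CH2Cl2, 0 °C) should give (R)-1-[2-(acetoxymethyl)-3,5,6-trimethoxyphenyl]tridecan-2-yl acetate F2. The unhindered primary benzylic acetate is removed selectively (Candida antarctica lipase B, phosphate buffer/MTBE) to give (R)-1-[2-(hydroxymethyl)-3,5,6-trimethoxyphenyl]tridecan-2-yl acetate F3. MnO2 in CH2Cl2 then oxidises the benzylic alcohol, and the sequence comes back to the route at 13.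

Step 9. The aldehyde-deactivated ring may be oxidised incompletely, or the highly electrophilic formylquinone may be over-oxidised or degraded by water before it is reduced. Fallback: setting out from 11, the oxidation is moved to a stage without a carbonyl group. (NH4)2Ce(NO3)6 in aqueous MeCN should give (3R)-6-methoxy-3-undecylisochroman-5,8-dione F4, and reductive acetylation (Zn, Ac2O, NaOAc) should give (3R)-6-methoxy-3-undecylisochroman-5,8-diyl diacetate F5. Ring opening with AcBr and ZnBr2 should give (R)-1-[3,6-diacetoxy-2-(bromomethyl)-5-methoxyphenyl]tridecan-2-yl acetate F6, and Kornblum oxidation (DMSO, NaHCO3) should give (R)-1-(3,6-diacetoxy-2-formyl-5-methoxyphenyl)tridecan-2-yl acetate F7. The two aryl acetates are then cleaved selectively in the presence of the alkyl acetate (NH4OAc, degassed aqueous MeOH), and the sequence comes back to the route at 15.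

Further compounds
F1 | step 6 | (R)-1-(2,3,5-trimethoxyphenyl)tridecan-2-yl acetate | CCCCCCCCCCC[C@H](Cc1c(OC)c(OC)cc(OC)c1)OC(C)=O
F2 | step 7 | (R)-1-[2-(acetoxymethyl)-3,5,6-trimethoxyphenyl]tridecan-2-yl acetate | CCCCCCCCCCC[C@H](Cc1c(OC)c(OC)cc(OC)c1COC(C)=O)OC(C)=O
F3 | step 7 | (R)-1-[2-(hydroxymethyl)-3,5,6-trimethoxyphenyl]tridecan-2-yl acetate | CCCCCCCCCCC[C@H](Cc1c(OC)c(OC)cc(OC)c1CO)OC(C)=O
F4 | step 9 | (3R)-6-methoxy-3-undecylisochroman-5,8-dione | CCCCCCCCCCC[C@H](CC1=C(C2)C(=O)C=C(OC)C1=O)O2
F5 | step 9 | (3R)-6-methoxy-3-undecylisochroman-5,8-diyl diacetate | CCCCCCCCCCC[C@H](Cc1c(OC(C)=O)c(OC)cc(OC(C)=O)c1C2)O2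
F6 | step 9 | (R)-1-[3,6-diacetoxy-2-(bromomethyl)-5-methoxyphenyl]tridecan-2-yl acetate | CCCCCCCCCCC[C@H](Cc1c(OC(C)=O)c(OC)cc(OC(C)=O)c1CBr)OC(C)=O
F7 | step 9 | (R)-1-(3,6-diacetoxy-2-formyl-5-methoxyphenyl)tridecan-2-yl acetate | CCCCCCCCCCC[C@H](Cc1c(OC(C)=O)c(OC)cc(OC(C)=O)c1C=O)OC(C)=O
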